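## Structural features

The target is a methyl tropone-carboxylate whose seven-membered ring is fused, through one C–O and one C–CH2 bond, to a dihydrofuran. The oxygen-bearing furan carbon (C9) is also the spiro atom of a cyclohexane (ring B). Going round ring B from C9 there are the methyl-bearing methine C8, two methylenes (C7, C6), the methine C5 with a 2-hydroxyprop-2-yl group, and the quaternary C10 with a methyl group and a 2-carboxyethyl chain (the remains of an opened ring A). The four stereocentres C5, C10, C9 and C8 are contiguous. The C8 methyl, the C9–O bond, the C10 methyl and the C5 carbinol lie on one face of ring B; the furan CH2 (C11) and the acid chain lie on the other; C9 and C10 are vicinal fully substituted carbons. Fragile groups are the tropone (hydrogenation, organometallics), its vinylogous keto ester, the tertiary alcohol, and the tertiary alkyl–oxygen bond at C9, whose acid ionisation would scramble the spiro centre. The real difficulty is the C9/C10 pair in the correct relation to C8, and then the timing of the seven-membered ring. The tropone differs from the ring of methyl 2,4-dihydroxy-3,6-dimethylbenzoate only by one CH between the methyl-bearing carbon and the fusion carbon, so a benzofuran can stand in for it until late. The key step exploits the fact that C9 is the α-carbon of a benzofuran-3-one whose enol oxygen sits on C11: tying that oxygen to C6 in a dihydropyran gives an allyl vinyl ether O–C11=C9 / C6–C5=C10, and a [3,3] shift forms C9–C10 and turns the pyran into ring B.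

## Logic of the disconnections

22 to 21 to 20. In 22 the ring bond between the tropone CH and the methyl-bearing carbon is cut and the bond from that carbon to the fusion carbon is restored, giving 21 with the extra carbon as CHCl2 on the former para carbon. Cutting the C–CHCl2 bond gives 20. The reason is that every earlier step can then run on a robust hexasubstituted benzene. The demand is heavy: the carbene must attack the para carbon of the phenoxide, and in the radical step the bond to the methyl-bearing neighbour must be the one that migrates.

20 to 18 (through 19). No skeletal bond is cut; the acid is traced to a primary alcohol, because an alcohol survives the methyl-metal addition that precedes it. The forward step must oxidise one primary alcohol beside a phenol and a tertiary alcohol.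

18 to 17. The two C–CH3 bonds of the carbinol are cut, leaving the C5 ester that the key step needs as an activating group. The addition must not epimerise C5 and must leave the aryl ester alone.

17 to 16. The C5–H and C6–H bonds are removed, giving the C5=C6 alkene that the key step leaves. The forward hydrogenation must deliver hydrogen to the face that carries the C10 chain.

16 to 14 (through 15). The two C11–H bonds go back to the furanone carbonyl and the free hydroxyl to its silyl ether. The carbonyl is the direct product of the key step; its removal must avoid cationic shifts and ionisation at C9.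

14 to 13. The C9–C10 bond is cut and the oxygen on C11 is joined to C6. This removes both fully substituted centres at once and leaves a compound with only two stereocentres (C6, C8). The demand is a concerted boat [3,3] shift from a pyran with the C6 alkenyl group cis to the C8 methyl and with the alkene methyl cis to C6.

13 to 12. The ring O–C11 bond is cut, giving a secondary alcohol and the furanone. The forward cyclodehydration must keep the C6–O bond intact so that 6R is carried over.

12 to 6 and 10 (through 11). The C5–C6 bond and the C10–CH3 bond are cut, giving an aldehyde and an ynoate. The forward step needs syn carbometalation with retention, preference for the aldehyde over the ketone, and it does not control C6.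

10 to 8 to 7 (through 9). The alkyne–ester bond and the O–Si bond are cut, ending at a commercial alkynol.

6 to 4 and 5. The C8–C9 bond is cut, giving a furanone nucleophile and an enal. The forward step must select one face of the β-carbon and stop at mono-addition.

4 to 1 and 2 (through 3). The aryl–C11 bond and the O–C9 bond are cut. Acylation can only occur at the single free ring position, which is ortho to the hydroxyl that closes the furanone.

## Other disconnections considered

Alternative 1: The cut removes the whole dihydrofuran (ring carbon–C11 and O–C9), separating a fully substituted tropone A2 from a ring B lactone with an exocyclic methylene at C9, A3. In the forward step BF3·OEt2 activates A2, the methylene attacks its only unsubstituted α-carbon, and the tertiary C9 cation is captured by the tropone oxygen ([8+2]) to give A1. A1 still needs loss of hydride and of the O-methyl group to become the tropone, and lactone opening.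
- In favour: it is convergent, both furan bonds and the spiro centre form in one step, and the seven-membered ring arrives ready-made. On this last point it is better than the chosen plan, which needs a late dearomatisation and ring expansion. The lactone also masks the alcohol and the acid together.
- Against: C9 arises by collapse of an open tertiary cation, so its configuration rests only on the bias of ring B, and that cation is flanked by C8–H and quaternary C10 and is prone to Wagner–Meerwein shifts. In the chosen plan C9 and C10 are tied together by suprafacial chirality transfer. The tropone can also react in [4+2] or [6+4] modes.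
- Comparison: A3 already contains C5, C8 and C10, so the stereochemical work moves into the fragment synthesis. Making C10 next to an sp2 C9 is somewhat easier than next to a second quaternary carbon, which is equal or slightly better than the chosen plan. The end game is shorter, the fragments longer; overall step count should be comparable.

Alternative 2: The cut opens two bonds of the seven-membered ring (C(CO2Me)–C(CH3) and CH(CH3)–C(O)), so the tropone is assembled on a furan. Rh2(O2CtBu)4 decomposes the siloxyvinyl diazo ester A6; the carbenoid cyclopropanates the methyl-bearing double bond of the spiro alkoxyfuran A5 and a Cope rearrangement gives the oxabicycle A4. Desilylation, β-elimination of the oxygen bridge and loss of water would then give the tropone.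
- In favour: every substituent of the tropone is placed by the choice of the two partners. There is no regiochemical question of the kind raised by the ring expansion of the chosen plan, so on this point it is better.
- Against: A5 is an electron-rich, acid-labile ketene-acetal-type furan that already carries all four stereocentres, so the key step solves none of the stereochemical problems. 2-Alkoxyfurans also tend to open to trienes after carbenoid attack instead of giving the bicycle.
- Comparison: this is the longest plan, because something like the Claisen step of the chosen route would still be needed to make A5.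

Alternative 3: The cut is at the C5–isopropenyl and C10–allyl bonds of ring B. CuBr·SMe2 with a chiral ferrocenyl diphosphine adds isopropenylmagnesium bromide to A8, and the magnesium enolate is allylated trans to the new group to give A7.
- In favour: two commodity reagents and one catalytic asymmetric step set C5 and C10 with their trans relation. C5 then needs no late hydrogenation, which is better than the chosen plan at that centre, and the start is simpler. Isopropenyl maps onto the carbinol and allyl onto the three-carbon acid chain.
- Against: an α-substituted enone is a poor acceptor in copper-catalysed asymmetric addition, and allylation of the hindered enolate at a carbon that becomes quaternary is slow. The ketone carbon of A7 must still become the spiro C9 with control relative to C10, the C8 methyl must be added, and the seven-membered ring is still to come.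
- Comparison: the start is quicker, but more steps follow the key step than in the chosen plan, where one step makes C9 and C10 together.

Key step: step 7

Remark on the chemistry: the labels C5 to C11 are those used above (C9 spiro carbon, C10 quaternary carbon, C8 the CH(CH3), C11 the furan CH2 or carbonyl carbon, C5 the ester or carbinol carbon, C6 and C7 the remaining ring carbons); in these labels the target is 5S,8R,9R,10R.

Remark on the chemistry: the precursor (6R,8R, Z-enoate) and the product (8R,9R,10R) were checked against the target and against the boat geometry and are mutually consistent, so they are used unchanged as 13 and 14. What the plain aldehyde addition does not control is C6; this is met by separating 12 from its C6 epimer, with inversion of the epimer as recycling. A trace of base is added to the thermolysis.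

Remark on the chemistry: crotonaldehyde is taken as the E isomer.

## Route

Step 1
Reactants: 1 atraric acid (methyl 2,4-dihydroxy-3,6-dimethylbenzoate); 2 chloroacetyl chloride
Product: 4 methyl 6-hydroxy-4,7-dimethyl-3-oxo-2,3-dihydro-1-benzofuran-5-carboxylate, via chloroketone 3 (not isolated)
Conditions: AlCl3, 1,2-dichloroethane, 0 to 40 °C; then NaOAc, MeOH, reflux
Reagents that add atoms: none
Why: Friedel–Crafts acylation can only occur at the single free ring carbon, which is ortho to the 4-hydroxyl, and the ortho-hydroxy α-chloroketone closes by intramolecular Williamson etherification (5-exo-tet) to the benzofuran-3(2H)-one; the 2-hydroxyl stays chelated to the ester.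

Step 2
Reactants: 4 methyl 6-hydroxy-4,7-dimethyl-3-oxo-2,3-dihydro-1-benzofuran-5-carboxylate; 5 (E)-but-2-enal (crotonaldehyde)
Product: 6 methyl 6-hydroxy-4,7-dimethyl-3-oxo-2-[(2R)-4-oxobutan-2-yl]-2,3-dihydro-1-benzofuran-5-carboxylate (both epimers at furanone C2)
Conditions: (S)-2-[diphenyl(trimethylsilyloxy)methyl]pyrrolidine (20 mol%), PhCO2H (20 mol%), toluene, 0 °C, 4 in slight excess
Reagents that add atoms: none
Why: Michael addition under iminium catalysis by a diarylprolinol silyl ether: the silyloxydiphenylmethyl group blocks one face of the E-iminium ion of 5, so the enol of 4 adds to the β-carbon from the open face and sets C8 as R. The furanone α-carbon is left unassigned because it becomes sp2 in step 6, and the excess of 4 is meant to suppress double addition.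

Step 3
Reactants: 7 pent-4-yn-1-ol
Product: 8 tert-butyldimethyl(pent-4-yn-1-yloxy)silane
Conditions: TBSCl, imidazole, CH2Cl2, 0 °C to rt
Reagents that add atoms: tert-butyldimethylsilyl chloride, CC(C)(C)[Si](C)(C)Cl
Why: Standard silylation of a primary alcohol; the silyl ether tolerates the organometallic steps and the thermolysis (a tert-butyl ester at this position would not survive 190 °C).

Step 4
Reactants: 8 tert-butyldimethyl(pent-4-yn-1-yloxy)silane
Product: 10 methyl 6-[(tert-butyldimethylsilyl)oxy]hex-2-ynoate, via lithium acetylide 9 (not isolated)
Conditions: n-BuLi, THF, −78 °C; then ClCO2Me, −78 to 0 °C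
Reagents that add atoms: methyl chloroformate, COC(=O)Cl
Why: Deprotonation of the terminal alkyne and C-acylation of the acetylide by the chloroformate gives the ynoate.

Step 5
Reactants: 10 methyl 6-[(tert-butyldimethylsilyl)oxy]hex-2-ynoate; 6 methyl 6-hydroxy-4,7-dimethyl-3-oxo-2-[(2R)-4-oxobutan-2-yl]-2,3-dihydro-1-benzofuran-5-carboxylate
Product: 12 methyl 2-[(2R,4R,5Z)-9-[(tert-butyldimethylsilyl)oxy]-4-hydroxy-5-(methoxycarbonyl)-6-methylnon-5-en-2-yl]-6-hydroxy-4,7-dimethyl-3-oxo-2,3-dihydro-1-benzofuran-5-carboxylate (the 6R alcohol; both epimers at furanone C2), via alkenylcuprate 11 (not isolated)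
Conditions: Me2CuLi (from CuI and MeLi), THF, −78 °C, then 10; then 6 pretreated with LiN(SiMe3)2 (1.0 equiv), −78 to −50 °C; NH4Cl (aq); chromatographic separation from the C6 epimer
Reagents that add atoms: lithium dimethylcuprate, [Li+].C[Cu-]C
Why: syn-Carbocupration of the ynoate puts the new methyl and copper cis, and the C-bound alkenylcuprate, kept cold, adds to the aldehyde with retention (alkenylcopper 1,2-addition), so the C10 methyl ends cis to C6 in the Z-enoate. The aldehyde reacts ahead of the vinylogous-ester-type aryl ketone and the phenol is masked as its lithium salt. Little 1,3-induction from C8 is expected, so 12 should form together with its C6 epimer and is separated from it.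

Step 6
Reactants: 12 the 6R alcohol
Product: 13 methyl (2R,4R)-2-[(2Z)-6-[(tert-butyldimethylsilyl)oxy]-1-methoxy-3-methyl-1-oxohex-2-en-2-yl]-7-hydroxy-4,6,9-trimethyl-3,4-dihydro-2H-pyrano[3,2-b][1]benzofuran-8-carboxylate (alkenyl on C6 and methyl on C8 cis)
Conditions: pyridinium p-toluenesulfonate (cat.), 4 Å molecular sieves, toluene, 80 °C
Reagents that add atoms: none
Why: Acid-catalysed attack of the C6 hydroxyl on the furanone carbonyl (6-exo-trig hemiketal) and loss of water toward the α-carbon gives the aromatic 3-alkoxybenzofuran (cyclodehydration). The C6–O bond is not broken, so 6R is retained and places the alkenyl group cis to the C8 methyl, while both α-epimers of 12 converge.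

Step 7
Reactants: 13 the cis-2-alkenyl dihydropyran fused to the benzofuran
Product: 14 dimethyl (2R,2'R,6'R)-2'-{3-[(tert-butyldimethylsilyl)oxy]propyl}-6-hydroxy-2',4,6',7-tetramethyl-3-oxo-3H-spiro[1-benzofuran-2,1'-cyclohex[3]ene]-3',5-dicarboxylate
Conditions: mesitylene (degassed), 2,6-lutidine (0.2 equiv), 190 °C, sealed tube
Reagents that add atoms: none
Why: The mechanism is a concerted thermal [3,3]-sigmatropic (Claisen) shift of the allyl vinyl ether O–C11=C9 / C6–C5=C10, in which O–C6 breaks while C9–C10 forms, C11 becomes the furanone carbonyl and the double bond moves to C5=C6. The closest known reactions are the rearrangement of 2-alkenyl-3,4-dihydro-2H-pyrans to cyclohex-3-enyl carbonyl compounds and that of 3-allyloxybenzofurans to 2-allylbenzofuran-3(2H)-ones. Ring B closes as a six-membered carbocycle by a pericyclic ring contraction (oxygen leaves the ring, carbon enters) through a boat in which C6 and C9 are bridgeheads of a bicyclo[2.2.2]-like array, because the two-atom tether C7–C8 rules out a chair. C9 is controlled by the C6 stereocentre: C10 can reach C9 only on the pyran face that carries the alkenyl group, which is cis to the C8 methyl, so the C9–O bond ends cis to that methyl (9R). C10 is controlled by the alkene geometry: the methyl cis to C6 points toward the C7–C8 bridge in the boat and ends cis to the C9–O bond, with the silyloxypropyl chain cis to C11 (10R). The step needs the concerted path to win over heterolysis of the allylic C6–O bond (which would cost the alkene geometry) and over elimination; the non-polar solvent, the trace of base and the C5 ester, which speeds the shift and destabilises an allyl cation, are meant to secure this. The syn relation of the C8 and C10 methyls in the boat is the reason for the high temperature, and the new carbonyl offsets the loss of furan aromaticity.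

Step 8
Reactants: 14 the spiro benzofuranone cyclohexene ester
Product: 16 dimethyl (2R,2'R,6'R)-6-hydroxy-2'-(3-hydroxypropyl)-2',4,6',7-tetramethyl-3H-spiro[1-benzofuran-2,1'-cyclohex[3]ene]-3',5-dicarboxylate, via benzylic alcohol 15 (not isolated)
Conditions: Et3SiH, CF3CO2H, CH2Cl2, 0 °C to rt; then K2CO3, MeOH
Reagents that add atoms: none
Why: Ionic hydrogenation: the electron-rich aryl ketone is protonated and reduced to the benzylic alcohol, which ionises to a cation stabilised by the ortho ring oxygen and the para hydroxyl and is reduced again to CH2. The acid also removes the primary silyl group, and the methanolysis cleaves any trifluoroacetate. The electron-poor enoate does not accept hydride, and the short cold exposure limits ionisation of the tertiary C9–O bond.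

Step 9
Reactants: 16 the deoxygenated enoate alcohol
Product: 17 dimethyl (2R,2'R,3'S,6'R)-6-hydroxy-2'-(3-hydroxypropyl)-2',4,6',7-tetramethyl-3H-spiro[1-benzofuran-2,1'-cyclohexane]-3',5-dicarboxylate
Conditions: [Ir(cod)(PCy3)(py)]PF6 (10 mol%), H2 (1 atm), CH2Cl2, rt
Reagents that add atoms: none
Why: Hydroxyl-directed hydrogenation with the cationic iridium catalyst: the primary hydroxyl of the chain, on the face of ring B opposite the C10 methyl, binds iridium, and hydrogen is delivered to C5 and C6 from that face, giving 5S (H cis to the chain, ester cis to the C10 methyl).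

Step 10
Reactants: 17 the saturated diester
Product: 18 methyl (2R,2'R,3'S,6'R)-6-hydroxy-3'-(2-hydroxypropan-2-yl)-2'-(3-hydroxypropyl)-2',4,6',7-tetramethyl-3H-spiro[1-benzofuran-2,1'-cyclohexane]-5-carboxylate
Conditions: MeLi (excess), CeCl3, THF, −78 to 0 °C
Reagents that add atoms: methyllithium, [Li]C
Why: Double addition of the methylcerium reagent to the aliphatic ester; the reagent is nucleophilic but hardly basic, so the epimerisable C5 should not be enolised. The aryl ester is shielded by two ortho substituents and by the neighbouring phenoxide.

Step 11
Reactants: 18 the triol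
Product: 20 3-[(2R,2'R,3'S,6'R)-6-hydroxy-3'-(2-hydroxypropan-2-yl)-5-(methoxycarbonyl)-2',4,6',7-tetramethyl-3H-spiro[1-benzofuran-2,1'-cyclohexan]-2'-yl]propanoic acid, via aldehyde 19 (not isolated)
Conditions: Dess–Martin periodinane, NaHCO3, CH2Cl2, 0 °C; then NaClO2, NaH2PO4, 2-methylbut-2-ene, t-BuOH–H2O, rt
Reagents that add atoms: sodium chlorite, [Na+].[O-]Cl=O
Why: Dess–Martin oxidation of the only primary alcohol, followed by Pinnick oxidation of the aldehyde. The tertiary alcohol cannot be oxidised, and the chelated, fully substituted phenol is expected to survive with the chlorine scavenger present.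

Step 12
Reactants: 20 the benzenoid hydroxy acid
Product: 21 3-[(2R,2'R,3'S,6'R)-3a-(dichloromethyl)-3'-(2-hydroxypropan-2-yl)-5-(methoxycarbonyl)-2',4,6',7-tetramethyl-6-oxo-3a,6-dihydro-3H-spiro[1-benzofuran-2,1'-cyclohexan]-2'-yl]propanoic acid (either configuration at C3a)
Conditions: CHCl3, NaOH (aq), 60 °C; then HCl (aq) to pH 3
Reagents that add atoms: chloroform, ClC(Cl)Cl
Why: Abnormal Reimer–Tiemann reaction: dichlorocarbene attacks the phenoxide at the para carbon (ring-fusion carbon C3a), which carries no hydrogen, so the adduct is trapped as the 4-dichloromethylcyclohexa-2,5-dienone. Both ortho carbons are also substituted and are more crowded by the solvated phenoxide and the ester, which is the basis for the para preference. The new quaternary centre is formed without control and disappears in step 13; the carboxylate and the hindered aryl ester should be stable to the base.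

Step 13
Reactants: 21 the 4-dichloromethyl dienone
Product: 22 CNP0448476.2, methyl (2R,2'R,3'S,6'R)-2'-(2-carboxyethyl)-3'-(2-hydroxypropan-2-yl)-2',5,6',8-tetramethyl-7-oxo-3,7-dihydrospiro[cyclohepta[b]furan-2,1'-cyclohexane]-6-carboxylate
Conditions: Bu3SnH, AIBN, benzene, 80 °C, slow addition
Reagents that add atoms: none
Why: Radical ring expansion of a 4-dichloromethyl dienone (Dowd–Beckwith-type 1,2-vinyl shift): the α-chloroalkyl radical adds 3-exo to the neighbouring methyl-bearing carbon, which is the acceptor carbon of the alkylidene keto ester; the cyclopropane reopens by cleavage of the old ring bond, and loss of the second chlorine atom from the ring-expanded radical gives the tropone. Addition to the other neighbour, an alkoxy-substituted enone carbon, is electronically disfavoured, which places the new CH between the methyl-bearing and the fusion carbon.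

## Compound list

1 | atraric acid (methyl 2,4-dihydroxy-3,6-dimethylbenzoate) | COC(=O)c1c(C)cc(O)c(C)c1O | starting material
2 | chloroacetyl chloride | ClCC(=O)Cl | starting material
3 | methyl 5-(chloroacetyl)-2,4-dihydroxy-3,6-dimethylbenzoate | COC(=O)c1c(C)c(C(=O)CCl)c(O)c(C)c1O | intermediate
4 | methyl 6-hydroxy-4,7-dimethyl-3-oxo-2,3-dihydro-1-benzofuran-5-carboxylate | COC(=O)c1c(C)c2C(=O)COc2c(C)c1O | intermediate
5 | (E)-but-2-enal (crotonaldehyde) | C/C=C/C=O | starting material
6 | methyl 6-hydroxy-4,7-dimethyl-3-oxo-2-[(2R)-4-oxobutan-2-yl]-2,3-dihydro-1-benzofuran-5-carboxylate (both epimers at furanone C2) | COC(=O)c1c(C)c2C(=O)C([C@H](C)CC=O)Oc2c(C)c1O | intermediate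
7 | pent-4-yn-1-ol | C#CCCCO | starting material
8 | tert-butyldimethyl(pent-4-yn-1-yloxy)silane | C#CCCCO[Si](C)(C)C(C)(C)C | intermediate
9 | {5-[(tert-butyldimethylsilyl)oxy]pent-1-yn-1-yl}lithium | [Li]C#CCCCO[Si](C)(C)C(C)(C)C | intermediate
10 | methyl 6-[(tert-butyldimethylsilyl)oxy]hex-2-ynoate | COC(=O)C#CCCCO[Si](C)(C)C(C)(C)C | intermediate
11 | lithium methyl{(2E)-6-[(tert-butyldimethylsilyl)oxy]-1-methoxy-3-methyl-1-oxohex-2-en-2-yl}cuprate (copper cis to the C3 methyl) | C/C(CCCO[Si](C)(C)C(C)(C)C)=C(\[Cu-]C)C(=O)OC.[Li+] | intermediate
12 | methyl 2-[(2R,4R,5Z)-9-[(tert-butyldimethylsilyl)oxy]-4-hydroxy-5-(methoxycarbonyl)-6-methylnon-5-en-2-yl]-6-hydroxy-4,7-dimethyl-3-oxo-2,3-dihydro-1-benzofuran-5-carboxylate (6R alcohol; both epimers at furanone C2) | COC(=O)c1c(C)c2C(=O)C([C@H](C)C[C@@H](O)/C(C(=O)OC)=C(\C)CCCO[Si](C)(C)C(C)(C)C)Oc2c(C)c1O | intermediate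
13 | methyl (2R,4R)-2-[(2Z)-6-[(tert-butyldimethylsilyl)oxy]-1-methoxy-3-methyl-1-oxohex-2-en-2-yl]-7-hydroxy-4,6,9-trimethyl-3,4-dihydro-2H-pyrano[3,2-b][1]benzofuran-8-carboxylate | COC(=O)c1c(C)c2c(c(C)c1O)OC1=C2O[C@@H](/C(C(=O)OC)=C(\C)CCCO[Si](C)(C)C(C)(C)C)C[C@H]1C | intermediate
14 | dimethyl (2R,2'R,6'R)-2'-{3-[(tert-butyldimethylsilyl)oxy]propyl}-6-hydroxy-2',4,6',7-tetramethyl-3-oxo-3H-spiro[1-benzofuran-2,1'-cyclohex[3]ene]-3',5-dicarboxylate | COC(=O)c1c(C)c2c(c(C)c1O)O[C@]1(C2=O)[C@H](C)CC=C(C(=O)OC)[C@@]1(C)CCCO[Si](C)(C)C(C)(C)C | intermediate
15 | C11 (furan C3) alcohol of 14, either configuration at the carbinol carbon | COC(=O)c1c(C)c2c(c(C)c1O)O[C@]1(C2O)[C@H](C)CC=C(C(=O)OC)[C@@]1(C)CCCO[Si](C)(C)C(C)(C)C | intermediate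
16 | dimethyl (2R,2'R,6'R)-6-hydroxy-2'-(3-hydroxypropyl)-2',4,6',7-tetramethyl-3H-spiro[1-benzofuran-2,1'-cyclohex[3]ene]-3',5-dicarboxylate | COC(=O)c1c(C)c2c(c(C)c1O)O[C@]1(C2)[C@H](C)CC=C(C(=O)OC)[C@@]1(C)CCCO | intermediate
17 | dimethyl (2R,2'R,3'S,6'R)-6-hydroxy-2'-(3-hydroxypropyl)-2',4,6',7-tetramethyl-3H-spiro[1-benzofuran-2,1'-cyclohexane]-3',5-dicarboxylate | COC(=O)c1c(C)c2c(c(C)c1O)O[C@]1(C2)[C@H](C)CC[C@H](C(=O)OC)[C@@]1(C)CCCO | intermediate
18 | methyl (2R,2'R,3'S,6'R)-6-hydroxy-3'-(2-hydroxypropan-2-yl)-2'-(3-hydroxypropyl)-2',4,6',7-tetramethyl-3H-spiro[1-benzofuran-2,1'-cyclohexane]-5-carboxylate | COC(=O)c1c(C)c2c(c(C)c1O)O[C@]1(C2)[C@H](C)CC[C@H](C(C)(C)O)[C@@]1(C)CCCO | intermediate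
19 | methyl (2R,2'R,3'S,6'R)-6-hydroxy-3'-(2-hydroxypropan-2-yl)-2',4,6',7-tetramethyl-2'-(3-oxopropyl)-3H-spiro[1-benzofuran-2,1'-cyclohexane]-5-carboxylate | COC(=O)c1c(C)c2c(c(C)c1O)O[C@]1(C2)[C@H](C)CC[C@H](C(C)(C)O)[C@@]1(C)CCC=O | intermediate
20 | 3-[(2R,2'R,3'S,6'R)-6-hydroxy-3'-(2-hydroxypropan-2-yl)-5-(methoxycarbonyl)-2',4,6',7-tetramethyl-3H-spiro[1-benzofuran-2,1'-cyclohexan]-2'-yl]propanoic acid | COC(=O)c1c(C)c2c(c(C)c1O)O[C@]1(C2)[C@H](C)CC[C@H](C(C)(C)O)[C@@]1(C)CCC(=O)O | intermediate
21 | 3-[(2R,2'R,3'S,6'R)-3a-(dichloromethyl)-3'-(2-hydroxypropan-2-yl)-5-(methoxycarbonyl)-2',4,6',7-tetramethyl-6-oxo-3a,6-dihydro-3H-spiro[1-benzofuran-2,1'-cyclohexan]-2'-yl]propanoic acid (either configuration at C3a) | COC(=O)C1=C(C)C2(C(Cl)Cl)C(=C(C)C1=O)O[C@]1(C2)[C@H](C)CC[C@H](C(C)(C)O)[C@@]1(C)CCC(=O)O | intermediate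
22 | CNP0448476.2, methyl (2R,2'R,3'S,6'R)-2'-(2-carboxyethyl)-3'-(2-hydroxypropan-2-yl)-2',5,6',8-tetramethyl-7-oxo-3,7-dihydrospiro[cyclohepta[b]furan-2,1'-cyclohexane]-6-carboxylate | COC(=O)c1c(C)cc2c(c(C)c1=O)O[C@]1(C2)[C@H](C)CC[C@H](C(C)(C)O)[C@@]1(C)CCC(=O)O | target

## Step count and least certain steps

Total step count: 13. Longest linear sequence: 11 (steps 1, 2 and 5 to 13; the branch through steps 3 and 4 is equally long).

Step 7 (key step). The most likely failure is that the concerted shift is slower than thermal heterolysis of the allylic C6–O bond, because the boat carries the syn methyls and allylic strain; this would lead to elimination or loss of the alkene geometry. Fallback: change from the thermal pericyclic shift to a metal-catalysed ionisation and recombination. Setting out from 13, zerovalent palladium (Pd2(dba)3, PPh3, THF, 60 °C) ionises the allylic enol ether to a π-allylpalladium and benzofuranolate pair held together by the C7–C8 tether. Ring closure at C10 (Tsuji–Trost-type formal [3,3], double inversion keeps the suprafacial sense) would return at 14. The face of the enolate is then no longer fixed by the oxygen tether, so the C9 selectivity would rest on the tether and the ligand. This fallback makes no new compound (F0).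

Step 12. The most likely failure is poor site selectivity of the carbene (attack at the methyl-bearing ortho carbon between the two oxygens or at the ester-bearing ortho carbon) together with low conversion, since all three activated carbons are substituted. Fallback: change from electrophilic dichloromethylation to a one-pot cyclopropanation and ring opening. Setting out from 20 as its trilithium salt, chlorocarbene generated from CH2Cl2 and lithium 2,2,6,6-tetramethylpiperidide (THF, −78 to 0 °C) adds across the para–meta bond of the phenoxide, and the chlorocyclopropane opens with loss of chloride to the tropone. This returns directly at 22 and bypasses 21 and the tin step. It makes no new compound (F0).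

Step 13. The most likely failure is migration of the wrong vinyl group (closure on the alkoxy-bearing neighbour, which would put the CH on the other side of the fusion carbon), or plain hydrodechlorination before rearrangement. Fallback: change from the radical to the anionic manifold, where the regiochemistry is set by conjugate addition to the doubly activated carbon only. Setting out from 21, KOt-Bu (THF, −40 °C) deprotonates the CHCl2 group; intramolecular Michael addition and fragmentation with loss of chloride should give the 4-chlorotropone F1. Its chlorine is then removed by formate reduction (Pd(OAc)2, PPh3, HCO2Na) to return at 22.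

Step 5. The most likely failure is poor facial selectivity in the addition to the aldehyde, since no control element is near C6; up to half of the material would then be the C6 epimer. Fallback: recycle by inversion instead of relying on the addition. The separated (6S)-alcohol F2 is converted by Mitsunobu reaction (4-nitrobenzoic acid, PPh3, diisopropyl azodicarboxylate) into the (6R) 4-nitrobenzoate F3, and methanolysis (K2CO3, MeOH) returns at 12.

Step 9. The most likely failure is weak direction by the remote primary hydroxyl, leading to hydrogen delivery from the wrong face; the C5 ester epimer so formed is probably the more stable one and cannot be corrected by equilibration. Fallback: change the directing group and the order of steps. Setting out from 14, NaBH4 with CeCl3·7H2O gives 15 (now isolated). Its rigid C11 hydroxyl lies on the same face as the chain and directs the same iridium catalyst to give the saturated C11 alcohol F4. Treatment with Et3SiH and CF3CO2H then removes the hydroxyl and the silyl group and returns at 17.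

## Further compounds

F0 | step 7 | none | none
F0 | step 12 | none | none
F1 | step 13 | 3-[(2R,2'R,3'S,6'R)-4-chloro-3'-(2-hydroxypropan-2-yl)-6-(methoxycarbonyl)-2',5,6',8-tetramethyl-7-oxo-3,7-dihydrospiro[cyclohepta[b]furan-2,1'-cyclohexan]-2'-yl]propanoic acid | COC(=O)c1c(C)c(Cl)c2c(c(C)c1=O)O[C@]1(C2)[C@H](C)CC[C@H](C(C)(C)O)[C@@]1(C)CCC(=O)O
F2 | step 5 | (6S)-epimer of 12, methyl 2-[(2R,4S,5Z)-9-[(tert-butyldimethylsilyl)oxy]-4-hydroxy-5-(methoxycarbonyl)-6-methylnon-5-en-2-yl]-6-hydroxy-4,7-dimethyl-3-oxo-2,3-dihydro-1-benzofuran-5-carboxylate | COC(=O)c1c(C)c2C(=O)C([C@H](C)C[C@H](O)/C(C(=O)OC)=C(\C)CCCO[Si](C)(C)C(C)(C)C)Oc2c(C)c1O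
F3 | step 5 | (6R) 4-nitrobenzoate of 12 | COC(=O)c1c(C)c2C(=O)C([C@H](C)C[C@@H](OC(=O)c3ccc(cc3)[N+](=O)[O-])/C(C(=O)OC)=C(\C)CCCO[Si](C)(C)C(C)(C)C)Oc2c(C)c1O
F4 | step 9 | dimethyl (2R,2'R,3'S,6'R)-2'-{3-[(tert-butyldimethylsilyl)oxy]propyl}-3,6-dihydroxy-2',4,6',7-tetramethyl-3H-spiro[1-benzofuran-2,1'-cyclohexane]-3',5-dicarboxylate (either configuration at C3) | COC(=O)c1c(C)c2c(c(C)c1O)O[C@]1(C2O)[C@H](C)CC[C@H](C(=O)OC)[C@@]1(C)CCCO[Si](C)(C)C(C)(C)C
A1 | alternative 1 | dihydrofuran-fused methoxycycloheptatriene lactone, the [8+2] adduct | COC(=O)C1=C(OC)C(C)=C2O[C@]3(CC2C=C1C)[C@H](C)CC[C@H](C(C)(C)O4)[C@@]3(C)CCC4=O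
A2 | alternative 1 | 3-methoxy-4-(methoxycarbonyl)-2,5-dimethyltropone | COC(=O)c1c(C)ccc(=O)c(C)c1OC
A3 | alternative 1 | ring B ε-lactone with exocyclic methylene at C9, configured at C5, C8 and C10 as in the target | C=C1[C@H](C)CC[C@H](C(C)(C)O2)[C@@]1(C)CCC2=O
A4 | alternative 2 | 8-oxabicyclo[3.2.1]octadiene with ketal bridgehead, the [4+3] adduct | O1[C@]2(CC3=CC4(C)OC13C(C)C(O[Si](C)(C)C(C)(C)C)=C4C(=O)OC)[C@H](C)CC[C@H](C(C)(C)O[Si](CC)(CC)CC)[C@@]2(C)CCCO[Si](C)(C)C(C)(C)C
A5 | alternative 2 | spiro-fused 2-alkoxyfuran (5-methyl-2,3-dihydrofuro[2,3-b]furan spiro-linked to silyl-protected ring B) | Cc1cc2c(o1)O[C@]1(C2)[C@H](C)CC[C@H](C(C)(C)O[Si](CC)(CC)CC)[C@@]1(C)CCCO[Si](C)(C)C(C)(C)C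
A6 | alternative 2 | methyl (3Z)-3-[(tert-butyldimethylsilyl)oxy]-2-diazopent-3-enoate | COC(=O)C(=[N+]=[N-])/C(O[Si](C)(C)C(C)(C)C)=C/C
A7 | alternative 3 | 2-allyl-2-methyl-3-isopropenylcyclohexanone, allyl and isopropenyl trans | O=C1CCC[C@H](C(C)=C)[C@@]1(C)CC=C
A8 | alternative 3 | 2-methylcyclohex-2-en-1-one | CC1=CCCCC1=O
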